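**Plan**
Retrosynthesis: remove the benzyl group from the 4'-oxygen. Then open ring C by cutting C3–C4 (CH2–C=O) together with C2–H, a retro-hydroacylation that leads to an achiral 2-(1-arylvinyloxy)benzaldehyde. Then cut formyl C–C4a (to an aryl bromide), C2=C3 (to an ester C=O) and O1–C2 (to the ring A phenol and the ring B acid).
Forward: ring A is brominated and joined to ring B as an aryl benzoate. The ester C=O is methylenated to the C2=C3 enol ether, Br is exchanged for CHO, and ring C closes last, before deprotection.
Enabling feature: C4 sits on C4a next to the O1-bearing C8a, C2 carries only H, O1 and ring B, and C3 is a bare CH2. Ring C is therefore the formal adduct of an aldehyde C–H bond across a 1,1-disubstituted enol ether C2=C3 that has no allylic hydrogen.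
Stereochemistry: the only stereocentre, C2 (S), arises in the ring closure under control of a chiral diphosphine on rhodium. Only a neutral step follows.

Key step: step 5

Assumption: precedent does not fix the sense of induction of the diphosphine on this substrate class. Both antipodes are commercial, and the antipode that delivers the 2S product is the one to be used.

Step 1
Reactants: 1 3,4,5-trimethoxyphenol
Product: 2 2-bromo-3,4,5-trimethoxyphenol
Conditions: NBS (1.0 equiv), CH2Cl2, −40 °C to 0 °C
Reagents that add atoms: N-bromosuccinimide, O=C1CCC(=O)N1Br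
Why: Electrophilic aromatic bromination in which the two free ring positions are equivalent by symmetry (each ortho to OH and flanked by OMe), so only mono- versus dibromination has to be controlled, by one equivalent of reagent at low temperature in an anhydrous medium.

Step 2
Reactants: 2 2-bromo-3,4,5-trimethoxyphenol; 3 4-(benzyloxy)-3-methoxybenzoic acid
Product: 4 2-bromo-3,4,5-trimethoxyphenyl 4-(benzyloxy)-3-methoxybenzoate
Conditions: DCC, DMAP (cat.), CH2Cl2, 0 °C to rt
Reagents that add atoms: none
Why: Steglich esterification, in which the acylpyridinium species acylates even an ortho-substituted phenol under neutral conditions that leave ArBr, OMe and OBn untouched.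

Step 3
Reactants: 4 2-bromo-3,4,5-trimethoxyphenyl 4-(benzyloxy)-3-methoxybenzoate
Product: 5 1-(benzyloxy)-4-[1-(2-bromo-3,4,5-trimethoxyphenoxy)ethenyl]-2-methoxybenzene
Conditions: Cp2TiMe2 (2.5 equiv), toluene, 70 °C, dark; filtration through basic alumina
Reagents that add atoms: dimethyltitanocene Cp2TiMe2, C[Ti](C)(C1C=CC=C1)C1C=CC=C1
Why: Petasis methylenation, in which thermally formed Cp2Ti=CH2 adds [2+2] to the ester carbonyl and cycloreverts to the enol ether; aryl benzoates are classic substrates of titanium methylidene reagents, and the non-acidic medium spares the acid-labile product as well as ArBr and OBn.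

Step 4
Reactants: 5 1-(benzyloxy)-4-[1-(2-bromo-3,4,5-trimethoxyphenoxy)ethenyl]-2-methoxybenzene
Product: 8 2-{1-[4-(benzyloxy)-3-methoxyphenyl]ethenyloxy}-4,5,6-trimethoxybenzaldehyde, via aryllithium 6 (not isolated), via lithium hemiaminal alkoxide 7 (not isolated)
Conditions: n-BuLi (1.05 equiv), THF, −78 °C; DMF, −78 °C to 0 °C; H2O
Reagents that add atoms: N,N-dimethylformamide, CN(C)C=O; n-butyllithium, [Li]CCCC (lithium of 6 and 7 only)
Why: Bromine–lithium exchange outruns deprotonation of the benzyl ether at −78 °C, the aryllithium is stabilised by its two flanking oxygens, and Bouveault-type formylation with DMF releases the aldehyde on a neutral aqueous quench that spares the enol ether.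

Step 5
Reactants: 8 2-{1-[4-(benzyloxy)-3-methoxyphenyl]ethenyloxy}-4,5,6-trimethoxybenzaldehyde
Product: 9 (2S)-2-[4-(benzyloxy)-3-methoxyphenyl]-5,6,7-trimethoxychroman-4-one
Conditions: [Rh(cod)Cl]2 (2.5 mol %), DTBM-SEGPHOS (5 mol %; the antipode that gives 2S), NaB[3,5-(CF3)2C6H3]4 (5 mol %), 4 Å MS, 1,4-dioxane, 80 °C
Reagents that add atoms: none
Why: Proposed new method: the cationic monovalent rhodium diphosphine complex should add oxidatively into the formyl C–H bond of 8, bind the tethered C2=C3 double bond, pass hydride to the substituted carbon C2 and then, from the seven-membered acyl alkyl rhodacycle of trivalent rhodium, eliminate reductively to make the C3–C4 (CH2–C=O) bond. The closest known reaction type is the enantioselective rhodium-catalysed intramolecular hydroacylation of 1,1-disubstituted alkenes, established for ortho-(2-substituted allyl)benzaldehydes (which give 3-substituted tetralones, the carbocyclic counterparts of ring C) and for N-(1-substituted vinyl)indole-2-carbaldehydes, whereas an aryl 1-arylvinyl ether as the alkene partner is untested. Ring C closes in a formal 6-endo-trig mode, the acyl carbon bonding to the terminal CH2. The only new stereocentre, C2, is fixed in the hydride transfer by the alkene face that the twofold-symmetric ligand pocket allows to bind, that is by catalyst control on an achiral substrate. The step needs endo insertion (Rh to CH2) over exo insertion (Rh to C2, leading to a 2-aryl-2-methylbenzofuran-3-one) and hydroacylation over decarbonylation: the aryl and aryloxy groups on C2 disfavour a tertiary Rh–C bond and an elimination that forms a quaternary centre, the alkene has no allylic hydrogen so that isomerisation cannot drain it, and the methoxy and enol ether oxygens flanking the formyl group can hold the acyl rhodium hydride against CO extrusion. The neutral aprotic medium leaves the base-sensitive C2–O1 bond of 9 closed, so that the configuration should persist.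

Step 6
Reactants: 9 (2S)-2-[4-(benzyloxy)-3-methoxyphenyl]-5,6,7-trimethoxychroman-4-one
Product: 10 agecorynin E, (2S)-2-(4-hydroxy-3-methoxyphenyl)-5,6,7-trimethoxychroman-4-one
Conditions: H2 (1 atm), Pd/C (10 wt %), EtOAc, rt, stopped after one equivalent of H2
Reagents that add atoms: none
Why: Hydrogenolysis of the primary benzyl aryl ether, a standard deprotection of benzylated flavanones, should be faster than cleavage of the hindered secondary C2–O1 bond or reduction of the donor-substituted aryl ketone, and the neutral medium avoids the base-induced opening to the chalcone that would racemise C2.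

**Compound list**
1 | 3,4,5-trimethoxyphenol | COc1cc(O)cc(OC)c1OC | starting material
2 | 2-bromo-3,4,5-trimethoxyphenol | COc1cc(O)c(Br)c(OC)c1OC | intermediate
3 | 4-(benzyloxy)-3-methoxybenzoic acid | COc1cc(C(=O)O)ccc1OCc1ccccc1 | starting material
4 | 2-bromo-3,4,5-trimethoxyphenyl 4-(benzyloxy)-3-methoxybenzoate | COc1cc(C(=O)Oc2cc(OC)c(OC)c(OC)c2Br)ccc1OCc1ccccc1 | intermediate
5 | 1-(benzyloxy)-4-[1-(2-bromo-3,4,5-trimethoxyphenoxy)ethenyl]-2-methoxybenzene | COc1cc(C(=C)Oc2cc(OC)c(OC)c(OC)c2Br)ccc1OCc1ccccc1 | intermediate
6 | aryllithium, Li in place of Br of 5 | COc1cc(C(=C)Oc2cc(OC)c(OC)c(OC)c2[Li])ccc1OCc1ccccc1 | intermediate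
7 | lithium hemiaminal alkoxide, adduct of 6 to DMF (racemic at the carbinol carbon) | COc1cc(C(=C)Oc2cc(OC)c(OC)c(OC)c2C(O[Li])N(C)C)ccc1OCc1ccccc1 | intermediate
8 | 2-{1-[4-(benzyloxy)-3-methoxyphenyl]ethenyloxy}-4,5,6-trimethoxybenzaldehyde | COc1cc(C(=C)Oc2cc(OC)c(OC)c(OC)c2C=O)ccc1OCc1ccccc1 | intermediate
9 | (2S)-2-[4-(benzyloxy)-3-methoxyphenyl]-5,6,7-trimethoxychroman-4-one | COc1cc([C@@H]2CC(=O)c3c(cc(OC)c(OC)c3OC)O2)ccc1OCc1ccccc1 | intermediate
10 | agecorynin E, (2S)-2-(4-hydroxy-3-methoxyphenyl)-5,6,7-trimethoxychroman-4-one | COc1cc([C@@H]2CC(=O)c3c(cc(OC)c(OC)c3OC)O2)ccc1O | target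

Total step count: 6. Longest linear sequence: 6 (1 to 10).

**Steps most likely to fail**

Step 5. The acyl rhodium hydride may lose CO. The hindered, electron-rich alkene may insert sluggishly or in the exo sense. Facial selectivity may be poor, or the cationic metal may promote hydrolysis of the enol ether.
- The fallback uses known chemistry, sets out from 1 and comes back at 9.
- 1 is C-acetylated ortho to the hydroxyl group (Ac2O, BF3·OEt2, 80 °C) to 1-(2-hydroxy-4,5,6-trimethoxyphenyl)ethan-1-one F1.
- Condensation with DMF dimethyl acetal (toluene, 100 °C) should give the enaminone (E)-3-(dimethylamino)-1-(2-hydroxy-4,5,6-trimethoxyphenyl)prop-2-en-1-one F2.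
- Aqueous HCl in CH2Cl2 closes F2 to 5,6,7-trimethoxy-4H-chromen-4-one F3.
- Asymmetric conjugate addition of commercial 4-(benzyloxy)-3-methoxyphenylboronic acid (COc1cc(B(O)O)ccc1OCc1ccccc1) to F3 should then deliver 9. The conditions are Pd(OCOCF3)2, t-BuPyOX (the antipode that gives 2S), NH4PF6 and H2O in ClCH2CH2Cl at 60 °C. This reaction type is established for chromones.

Step 3. Methylenation of the hindered, donor-substituted aryl benzoate may stay incomplete. Aryloxide may be lost at the titanacycle stage, or the enol ether may hydrolyse on isolation.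
- The fallback builds the enol ether by etherification and elimination, sets out from 2 and comes back at 5.
- Commercial 1-[4-(benzyloxy)-3-methoxyphenyl]-2-bromoethanone is reduced (NaBH4, MeOH, 0 °C) to racemic 1-[4-(benzyloxy)-3-methoxyphenyl]-2-bromoethan-1-ol F4.
- Mitsunobu etherification of F4 with 2 (PPh3, DIAD, THF) should give racemic 1-(benzyloxy)-4-[2-bromo-1-(2-bromo-3,4,5-trimethoxyphenoxy)ethyl]-2-methoxybenzene F5.
- Dehydrobromination through the benzylic hydrogen (KOtBu, THF, 0 °C) gives 5.

Step 4. The aryllithium may be protonated or butylated before it is formylated. On warming it may expel the enolate from the ortho position. The enol ether may hydrolyse during quench and chromatography.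
- The fallback brings in the formyl group before the enol ether, needs no organolithium, sets out from 1 and comes back at 8.
- 1 is ortho-formylated (MgCl2, Et3N, paraformaldehyde, MeCN, reflux; Casnati–Skattebøl formylation) to 2-hydroxy-4,5,6-trimethoxybenzaldehyde F6.
- Mitsunobu etherification of F6 with the bromohydrin F4, made as above, should give racemic 2-{1-[4-(benzyloxy)-3-methoxyphenyl]-2-bromoethoxy}-4,5,6-trimethoxybenzaldehyde F7.
- KOtBu in THF at −20 °C removes HBr and gives 8. The aldehyde is non-enolisable and strongly donor-substituted, so it is a poor electrophile under these conditions.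

**Further compounds**
F1 | step 5 | 1-(2-hydroxy-4,5,6-trimethoxyphenyl)ethan-1-one | CC(=O)c1c(O)cc(OC)c(OC)c1OC
F2 | step 5 | (E)-3-(dimethylamino)-1-(2-hydroxy-4,5,6-trimethoxyphenyl)prop-2-en-1-one | CN(C)/C=C/C(=O)c1c(O)cc(OC)c(OC)c1OC
F3 | step 5 | 5,6,7-trimethoxy-4H-chromen-4-one | COc1cc2occc(=O)c2c(OC)c1OC
F4 | step 3 | racemic 1-[4-(benzyloxy)-3-methoxyphenyl]-2-bromoethan-1-ol | COc1cc(C(O)CBr)ccc1OCc1ccccc1
F5 | step 3 | racemic 1-(benzyloxy)-4-[2-bromo-1-(2-bromo-3,4,5-trimethoxyphenoxy)ethyl]-2-methoxybenzene | COc1cc(C(CBr)Oc2cc(OC)c(OC)c(OC)c2Br)ccc1OCc1ccccc1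
F6 | step 4 | 2-hydroxy-4,5,6-trimethoxybenzaldehyde | COc1cc(O)c(C=O)c(OC)c1OC
F7 | step 4 | racemic 2-{1-[4-(benzyloxy)-3-methoxyphenyl]-2-bromoethoxy}-4,5,6-trimethoxybenzaldehyde | COc1cc(C(CBr)Oc2cc(OC)c(OC)c(OC)c2C=O)ccc1OCc1ccccc1
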